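**Retrosynthetic overview**

- Feature: on ring A, C5–OH and C8–OMe are para, C7 carries oxygen and C6 hydrogen. This is the C1(=O)/C2(H)/C3(OR)/C4(OMe) array of a 3-alkoxy-4-methoxycyclobut-2-enone, which can be grafted onto the C4a=C8a double bond of a preformed 4-pyranone (ring C).
- Last disconnection: the O7–CH2CH2SiMe3 bond (fluoride), which leaves the 4'-O-prenyl ether untouched.
- Key disconnection: C4a–C5, closing ring A by thermal ring expansion of a 4-methoxy-4-(pyranonyl)cyclobutenone. That precursor comes from C8–C8a bond formation (C-lithiated 2-aryl-3-methoxy-4-pyranone plus a 2-(trimethylsilyl)ethyl semisquarate) and O-methylation.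
- Fragments: the arylpyranone by Suzuki–Miyaura coupling of 2-iodo-3-methoxy-4-pyranone with a 4-prenyloxyphenyl boronate; the semisquarate from squaric acid via dichloride, diester and hydride reduction with transposition.
- Ring order: ring B and ring C are bought rings joined by the C2–C1' bond; ring A is formed last.

Key step: step 9

Assumption: the phenolic boron building block is used as its commercial pinacol ester, and hindered lithium amide metalation of the 2-aryl-3-methoxy-4-pyranone is taken to occur at the CH next to the ring oxygen, as it does at C2 of chromones.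

**Route**

Step 1
Reactants: 1 squaric acid (3,4-dihydroxycyclobut-3-ene-1,2-dione)
Product: 2 squaryl dichloride (3,4-dichlorocyclobut-3-ene-1,2-dione)
Conditions: (COCl)2 (2.2 equiv), cat. DMF, CH2Cl2, 40 °C
Reagents that add atoms: oxalyl chloride, ClC(=O)C(Cl)=O
Why: Chloroiminium-mediated conversion of the two vinylogous carboxylic acid hydroxyls into vinylogous acid chlorides (acid chloride formation).

Step 2
Reactants: 2 squaryl dichloride; 3 2-(trimethylsilyl)ethanol
Product: 4 3,4-bis[2-(trimethylsilyl)ethoxy]cyclobut-3-ene-1,2-dione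
Conditions: 3 (2.1 equiv), iPr2NEt (2.2 equiv), CH2Cl2, −20 → 0 °C
Reagents that add atoms: none
Why: Addition–elimination of the alcohol at both vinylogous acid chloride carbons (esterification), run with base so that no acid reaches the β-silylethyl groups.

Step 3
Reactants: 4 3,4-bis[2-(trimethylsilyl)ethoxy]cyclobut-3-ene-1,2-dione
Product: 6 3-[2-(trimethylsilyl)ethoxy]cyclobut-3-ene-1,2-dione, via hydroxycyclobutenone 5 (not isolated)
Conditions: LiAlH(OtBu)3 (1.05 equiv), THF, −78 → −40 °C; 1 M HCl work-up; then cat. conc. HCl, wet CH2Cl2, 0 °C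
Reagents that add atoms: water, O
Why: Hydride adds 1,2 to one carbonyl of the symmetric diester to give racemic alcohol 5, whose acid-promoted ionization, capture of the alkoxy-stabilized cyclobutenyl cation by water at the distal alkoxy carbon and loss of 2-(trimethylsilyl)ethanol (allylic transposition with enol ether hydrolysis) should deliver the semisquarate, the stereocenter of 5 being destroyed.

Step 4
Reactants: 7 3-hydroxy-4H-pyran-4-one
Product: 8 3-hydroxy-2-iodo-4H-pyran-4-one
Conditions: NIS (1.05 equiv), DMF, 0 °C → rt, dark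
Reagents that add atoms: N-iodosuccinimide, O=C1CCC(=O)N1I
Why: Electrophilic iodination of the enolic 3-hydroxypyranone at C2, the carbon ortho to the hydroxyl, as in other substitutions of 3-hydroxy-4-pyranones.

Step 5
Reactants: 8 3-hydroxy-2-iodo-4H-pyran-4-one
Product: 9 2-iodo-3-methoxy-4H-pyran-4-one
Conditions: MeI (1.5 equiv), K2CO3, DMF, rt
Reagents that add atoms: iodomethane, CI
Why: Williamson O-methylation of the acidic enol hydroxyl.

Step 6
Reactants: 10 4-(4,4,5,5-tetramethyl-1,3,2-dioxaborolan-2-yl)phenol; 11 1-bromo-3-methylbut-2-ene (prenyl bromide)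
Product: 12 4,4,5,5-tetramethyl-2-[4-(3-methylbut-2-enyloxy)phenyl]-1,3,2-dioxaborolane
Conditions: K2CO3, DMF, rt
Reagents that add atoms: none
Why: Williamson etherification of the phenoxide with the primary allylic bromide (SN2), the pinacol boronate being inert to anhydrous carbonate.

Step 7
Reactants: 9 2-iodo-3-methoxy-4H-pyran-4-one; 12 4,4,5,5-tetramethyl-2-[4-(3-methylbut-2-enyloxy)phenyl]-1,3,2-dioxaborolane
Product: 13 3-methoxy-2-[4-(3-methylbut-2-enyloxy)phenyl]-4H-pyran-4-one
Conditions: Pd(PPh3)4 (5 mol %), K2CO3, dioxane/H2O (5:1), 70 °C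
Reagents that add atoms: none
Why: Suzuki–Miyaura coupling, in which the C2–I bond (a vinylogous acyl iodide) should add to zerovalent palladium far faster than the trisubstituted allylic ether can ionize, so the prenyl group should persist.

Step 8
Reactants: 13 3-methoxy-2-[4-(3-methylbut-2-enyloxy)phenyl]-4H-pyran-4-one; 6 3-[2-(trimethylsilyl)ethoxy]cyclobut-3-ene-1,2-dione
Product: 16 4-methoxy-4-{5-methoxy-4-oxo-6-[4-(3-methylbut-2-enyloxy)phenyl]-4H-pyran-2-yl}-3-[2-(trimethylsilyl)ethoxy]cyclobut-2-en-1-one (racemic), via 6-lithiopyranone 14 (not isolated), via lithium cyclobutenolate 15 (not isolated)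
Conditions: LiTMP (1.1 equiv), THF, −78 °C, 13 added to the base; 6 (1.2 equiv), −78 °C; MeOTf (2.5 equiv), −78 → −20 °C; aq. NaHCO3
Reagents that add atoms: methyl trifluoromethanesulfonate, COS(=O)(=O)C(F)(F)F
Why: Deprotonative lithiation at the sp2 CH next to the ring oxygen (the pattern of chromone 2-lithiation, the other side of the ring being blocked), 1,2-addition of the vinyllithium to the more electrophilic carbonyl of 6 (the one attached to the alkoxy-bearing carbon and outside the vinylogous ester) and Williamson-type O-methylation of the tertiary lithium alkoxide by MeOTf should give 16, whose new quaternary carbon forms as a racemate and is planarized in step 9.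

Step 9
Reactants: 16 4-methoxy-4-{5-methoxy-4-oxo-6-[4-(3-methylbut-2-enyloxy)phenyl]-4H-pyran-2-yl}-3-[2-(trimethylsilyl)ethoxy]cyclobut-2-en-1-one (racemic)
Product: 19 5-hydroxy-3,8-dimethoxy-2-[4-(3-methylbut-2-enyloxy)phenyl]-7-[2-(trimethylsilyl)ethoxy]chromen-4-one, via dienylketene 17 (not isolated), via cyclohexadienone 18 (not isolated)
Conditions: degassed PhMe (0.01 M), 110 °C
Reagents that add atoms: none
Why: Moore rearrangement: heating opens the cyclobutenone by conrotatory four-electron electrocyclic cleavage of its C1–C4 bond, the 4-methoxy donor rotating outward so that the pyranone lies cis to the ketene in (Z)-dienylketene 17. A thermal disrotatory six-electron electrocyclization then joins the electrophilic ketene carbon to the nucleophilic CH carbon of the pyranone (β-carbon of its enol ether, α to its carbonyl), forming the C4a–C5 bond and closing the six-membered carbocyclic ring A as dienone 18, which should enolize at once to the 5-hydroxy arene hydrogen-bonded to the C4 carbonyl. The closest known reactions are the ring expansions of 4-aryl-, 4-heteroaryl- and 4-alkenyl-4-alkoxycyclobutenones to 4-alkoxyphenols; here the enol-ether double bond of a 4-pyranone takes the alkenyl role. No stereocenter survives, since the quaternary carbon of 16 and the transient C4a–H centre of 18 both become sp2. The step needs outward torquoselectivity of the methoxy group, secured by its donor character, and a single closure site, secured because the only other neighbour of the attachment carbon is the ring oxygen; the fixed connectivity of the four cyclobutenone carbons then places OH at C5, H at C6, the silylethyl ether at C7 and OMe at C8, with no 6-alkoxy isomer possible. High dilution should suppress intermolecular ketene reactions, and 110 °C lies well below the temperature of aryl prenyl ether Claisen rearrangement.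

Step 10
Reactants: 19 5-hydroxy-3,8-dimethoxy-2-[4-(3-methylbut-2-enyloxy)phenyl]-7-[2-(trimethylsilyl)ethoxy]chromen-4-one
Product: 20 5,7-dihydroxy-3,8-dimethoxy-2-[4-(3-methylbut-2-enyloxy)phenyl]chromen-4-one (5,7-dihydroxy-3,8-dimethoxy-4'-prenyloxyflavone)
Conditions: Bu4NF (3 equiv), THF, 50 °C; aq. NH4Cl
Reagents that add atoms: none
Why: Fluoride attacks silicon and triggers a β-elimination (Peterson-type fragmentation) that expels ethene and the vinylogously acidic 7-phenoxide, while the methyl and prenyl ethers are inert to fluoride.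

**Compound list**

1 | squaric acid (3,4-dihydroxycyclobut-3-ene-1,2-dione) | OC1=C(O)C(=O)C1=O | starting material
2 | squaryl dichloride (3,4-dichlorocyclobut-3-ene-1,2-dione) | ClC1=C(Cl)C(=O)C1=O | intermediate
3 | 2-(trimethylsilyl)ethanol | C[Si](C)(C)CCO | starting material
4 | 3,4-bis[2-(trimethylsilyl)ethoxy]cyclobut-3-ene-1,2-dione | C[Si](C)(C)CCOC1=C(OCC[Si](C)(C)C)C(=O)C1=O | intermediate
5 | 4-hydroxy-2,3-bis[2-(trimethylsilyl)ethoxy]cyclobut-2-en-1-one (racemic) | O=C1C(OCC[Si](C)(C)C)=C(OCC[Si](C)(C)C)C1O | intermediate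
6 | 3-[2-(trimethylsilyl)ethoxy]cyclobut-3-ene-1,2-dione | O=C1C=C(OCC[Si](C)(C)C)C1=O | intermediate
7 | 3-hydroxy-4H-pyran-4-one | O=c1ccocc1O | starting material
8 | 3-hydroxy-2-iodo-4H-pyran-4-one | O=c1ccoc(I)c1O | intermediate
9 | 2-iodo-3-methoxy-4H-pyran-4-one | COc1c(I)occc1=O | intermediate
10 | 4-(4,4,5,5-tetramethyl-1,3,2-dioxaborolan-2-yl)phenol | CC1(C)OB(c2ccc(O)cc2)OC1(C)C | starting material
11 | 1-bromo-3-methylbut-2-ene (prenyl bromide) | CC(C)=CCBr | starting material
12 | 4,4,5,5-tetramethyl-2-[4-(3-methylbut-2-enyloxy)phenyl]-1,3,2-dioxaborolane | CC(C)=CCOc1ccc(B2OC(C)(C)C(C)(C)O2)cc1 | intermediate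
13 | 3-methoxy-2-[4-(3-methylbut-2-enyloxy)phenyl]-4H-pyran-4-one | COc1c(-c2ccc(OCC=C(C)C)cc2)occc1=O | intermediate
14 | {5-methoxy-4-oxo-6-[4-(3-methylbut-2-enyloxy)phenyl]-4H-pyran-2-yl}lithium | [Li]c1cc(=O)c(OC)c(-c2ccc(OCC=C(C)C)cc2)o1 | intermediate
15 | lithium 1-{5-methoxy-4-oxo-6-[4-(3-methylbut-2-enyloxy)phenyl]-4H-pyran-2-yl}-4-oxo-2-[2-(trimethylsilyl)ethoxy]cyclobut-2-en-1-olate (racemic) | [Li+].[O-]C1(c2cc(=O)c(OC)c(-c3ccc(OCC=C(C)C)cc3)o2)C(OCC[Si](C)(C)C)=CC1=O | intermediate
16 | 4-methoxy-4-{5-methoxy-4-oxo-6-[4-(3-methylbut-2-enyloxy)phenyl]-4H-pyran-2-yl}-3-[2-(trimethylsilyl)ethoxy]cyclobut-2-en-1-one (racemic) | O=C1C=C(OCC[Si](C)(C)C)C1(OC)c1cc(=O)c(OC)c(-c2ccc(OCC=C(C)C)cc2)o1 | intermediate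
17 | (3Z)-4-methoxy-4-{5-methoxy-4-oxo-6-[4-(3-methylbut-2-enyloxy)phenyl]-4H-pyran-2-yl}-3-[2-(trimethylsilyl)ethoxy]buta-1,3-dien-1-one | O=C=C/C(OCC[Si](C)(C)C)=C(/OC)c1cc(=O)c(OC)c(-c2ccc(OCC=C(C)C)cc2)o1 | intermediate
18 | 3,8-dimethoxy-2-[4-(3-methylbut-2-enyloxy)phenyl]-7-[2-(trimethylsilyl)ethoxy]-4aH-chromene-4,5-dione (racemic) | COC1=C(c2ccc(OCC=C(C)C)cc2)OC2=C(OC)C(OCC[Si](C)(C)C)=CC(=O)C2C1=O | intermediate
19 | 5-hydroxy-3,8-dimethoxy-2-[4-(3-methylbut-2-enyloxy)phenyl]-7-[2-(trimethylsilyl)ethoxy]chromen-4-one | COc1c(-c2ccc(OCC=C(C)C)cc2)oc2c(OC)c(OCC[Si](C)(C)C)cc(O)c2c1=O | intermediate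
20 | 5,7-dihydroxy-3,8-dimethoxy-2-[4-(3-methylbut-2-enyloxy)phenyl]chromen-4-one | COc1c(-c2ccc(OCC=C(C)C)cc2)oc2c(OC)c(O)cc(O)c2c1=O | target

**Step count**

Total: 10 steps. Longest linear sequence: 6 steps (7 → 8 → 9 → 13 → 16 → 19 → 20, steps 4, 5, 7, 8, 9, 10; the squarate branch, steps 1, 2, 3, 8, 9, 10, is equally long).

**Steps most likely to fail**

1. Step 8. The lithiated pyranone may add in conjugate fashion to pyranone that is not yet metalated. The organolithium may also attack the CH carbon or the vinylogous ester carbonyl of 6 instead of the intended carbonyl, and MeOTf may alkylate the pyranone carbonyl oxygen instead of the hindered alkoxide. The fallback sets out from 13 and returns at 16. Compound 13 is zincated at the same CH with TMPZnCl·LiCl (THF, 25 °C), giving a carbon–zinc species that does not add to pyranones, and quenched with I2 to give 6-iodo-3-methoxy-2-[4-(3-methylbut-2-enyloxy)phenyl]-4H-pyran-4-one F1. Iodine–magnesium exchange with iPrMgCl·LiCl (THF, −78 °C), now with no unmetalated pyranone present, addition of 6 and quench with aqueous NH4Cl should give 4-hydroxy-4-{5-methoxy-4-oxo-6-[4-(3-methylbut-2-enyloxy)phenyl]-4H-pyran-2-yl}-3-[2-(trimethylsilyl)ethoxy]cyclobut-2-en-1-one F2. This alcohol is isolated and O-methylated under neutral conditions with MeI and Ag2O (MeCN, rt) to give 16.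

2. Step 9. The ketene may be consumed by intermolecular reactions or by opening with inward rotation of the methoxy group before it closes onto the pyranone carbon, and prolonged heating would begin to endanger the prenyl ether. The fallback carries the ring expansion out on the free alcohol, the parent substrate of this reaction and a stronger outward-rotating donor, and introduces the methyl group only after ring A exists; it does not help if closure onto the pyranone carbon itself is the failing event. It sets out from lithium alkoxide 15, which is quenched with aqueous NH4Cl in place of MeOTf to give cyclobutenol F2, and returns at 19. Heating F2 in degassed toluene at 100 °C under argon should give 5,8-dihydroxy-3-methoxy-2-[4-(3-methylbut-2-enyloxy)phenyl]-7-[2-(trimethylsilyl)ethoxy]chromen-4-one F3. The crude hydroquinone is methylated at once with MeI (1.05 equiv) and K2CO3 in acetone at rt under argon; the 5-hydroxyl is chelated to the C4 carbonyl and should stay free, so only O8 reacts, giving 19.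

3. Step 3. Acid may also remove the second 2-(trimethylsilyl)ethyl group by β-silyl fragmentation during the transposition, and hydride may reduce the product further. The fallback avoids both hydride and acid; it sets out from 2 and returns at 6. Compound 2 is treated with one equivalent of 3 and iPr2NEt (CH2Cl2, −40 °C) to give 3-chloro-4-[2-(trimethylsilyl)ethoxy]cyclobut-3-ene-1,2-dione F4. The remaining vinylogous acid chloride is then reduced with Bu3SnH (1.0 equiv) and catalytic Pd(PPh3)4 (THF, 0 °C), in the manner of the palladium-catalysed reduction of acid chlorides to aldehydes, to give 6.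

**Further compounds**

F1 | step 8 | 6-iodo-3-methoxy-2-[4-(3-methylbut-2-enyloxy)phenyl]-4H-pyran-4-one | COc1c(-c2ccc(OCC=C(C)C)cc2)oc(I)cc1=O
F2 | step 8 | 4-hydroxy-4-{5-methoxy-4-oxo-6-[4-(3-methylbut-2-enyloxy)phenyl]-4H-pyran-2-yl}-3-[2-(trimethylsilyl)ethoxy]cyclobut-2-en-1-one (racemic) | O=C1C=C(OCC[Si](C)(C)C)C1(O)c1cc(=O)c(OC)c(-c2ccc(OCC=C(C)C)cc2)o1
F3 | step 9 | 5,8-dihydroxy-3-methoxy-2-[4-(3-methylbut-2-enyloxy)phenyl]-7-[2-(trimethylsilyl)ethoxy]chromen-4-one | COc1c(-c2ccc(OCC=C(C)C)cc2)oc2c(O)c(OCC[Si](C)(C)C)cc(O)c2c1=O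
F4 | step 3 | 3-chloro-4-[2-(trimethylsilyl)ethoxy]cyclobut-3-ene-1,2-dione | O=C1C(=O)C(OCC[Si](C)(C)C)=C1Cl
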